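**Retrosynthetic overview**

- The route rests on ring A of unit 1 (C4a, C5–C8, C8a, carrying 5-OH and 7-OMe). It is an acylphloroglucinol fused through C4a–C8a to the pyranone that holds C2, so it is made last: the C4a–C5 bond is formed from an acylketene chain on C6 of an (S)-2-aryl-2,3-dihydro-4H-pyran-4-one (dioxinone thermolysis), followed by 7-O-methylation and debenzylation.
- The dihydropyranone (ring C of unit 1) comes from cyclodehydration of a δ-hydroxy diketo-dioxinone, itself from Claisen acylation of a keto-dioxinone dianion by a β-silyloxy Weinreb amide.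
- The Weinreb amide comes from Suzuki coupling (C3'–C6'' bond) of 6-iodo-4'-O-benzyl-(S)-sakuranetin with an arylboronate whose (S)-carbinol is set by asymmetric transfer hydrogenation.
- Ring order: rings of unit 2 from the chiral pool, then ring C of unit 1, then ring A of unit 1.

Key step: step 11

Remark (numbering): unit 1 is the 4'-methoxyflavanone (rings A/C, ring B primed); unit 2 is the sakuranetin half (double primes; its hydroxyphenyl ring triple primes).
Remark (assumptions): the C3'–C6'' axis carries only three small ortho oxygen substituents and is treated as freely rotating, in line with the target having no axial descriptor; (S)-sakuranetin is taken as purchasable in enantiopure form.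
Remark (design): the 5''-OH is left free throughout. It directs iodination to C6'', its phenoxide shields the unit-2 chromanone in the basic steps 7 and 9, and its hydrogen bond to C4''=O keeps it out of the acylketene and methylation steps. The carbinol is set on the small fragment so that unit 2 meets no reducing agent or strong Lewis acid.

**Route**

Step 1
Reactants: 1 methyl 3-bromo-4-methoxybenzoate; 2 N-methoxy-N-methylacetamide
Product: 3 3-(3-bromo-4-methoxyphenyl)-N-methoxy-N-methyl-3-oxopropanamide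
Conditions: 2 (2.2 equiv), LiN(iPr)2 (2.2 equiv), THF, −78 °C; then 1, −78 → −30 °C; AcOH
Reagents that add atoms: none
Why: Crossed Claisen condensation in which the lithium enolate of the Weinreb acetamide acylates on the methyl ester and a second equivalent of enolate deprotonates the β-keto amide as it forms, which stops further addition.

Step 2
Reactants: 3 3-(3-bromo-4-methoxyphenyl)-N-methoxy-N-methyl-3-oxopropanamide
Product: 4 (S)-3-(3-bromo-4-methoxyphenyl)-3-hydroxy-N-methoxy-N-methylpropanamide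
Conditions: RuCl(p-cymene)[(S,S)-TsDPEN] (1 mol %), HCO2H/Et3N (5:2), EtOAc, 30 °C
Reagents that add atoms: none
Why: Noyori asymmetric transfer hydrogenation, in which the (S,S)-TsDPEN ruthenium hydride reduces the aryl ketone from the face fixed by the aryl/η6-arene contact, giving the (S)-carbinol as with acetophenone and leaving the N–O bond and the aryl bromide untouched.

Step 3
Reactants: 4 (S)-3-(3-bromo-4-methoxyphenyl)-3-hydroxy-N-methoxy-N-methylpropanamide
Product: 5 (S)-3-(3-bromo-4-methoxyphenyl)-N-methoxy-N-methyl-3-(triethylsilyloxy)propanamide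
Conditions: Et3SiCl, imidazole, DMF, 0 °C → rt
Reagents that add atoms: chlorotriethylsilane, CC[Si](Cl)(CC)CC
Why: Standard silylation of the secondary benzylic alcohol, which blocks alkoxide formation and retro-aldol cleavage in the later basic steps and is removable by fluoride.

Step 4
Reactants: 5 (S)-3-(3-bromo-4-methoxyphenyl)-N-methoxy-N-methyl-3-(triethylsilyloxy)propanamide
Product: 6 (S)-N-methoxy-3-[4-methoxy-3-(4,4,5,5-tetramethyl-1,3,2-dioxaborolan-2-yl)phenyl]-N-methyl-3-(triethylsilyloxy)propanamide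
Conditions: B2pin2, PdCl2(dppf) (5 mol %), KOAc, 1,4-dioxane, 85 °C
Reagents that add atoms: bis(pinacolato)diboron, CC1(C)OB(OC1(C)C)B1OC(C)(C)C(C)(C)O1
Why: Miyaura borylation of the aryl bromide with the weak base KOAc, under which the Weinreb amide and the silyl ether are stable.

Step 5
Reactants: 7 (S)-sakuranetin, (2S)-5-hydroxy-2-(4-hydroxyphenyl)-7-methoxychroman-4-one
Product: 8 (2S)-2-(4-benzyloxyphenyl)-5-hydroxy-7-methoxychroman-4-one
Conditions: BnOH (1.05 equiv), PPh3, DIAD, THF, 0 °C → rt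
Reagents that add atoms: benzyl alcohol, OCc1ccccc1
Why: Mitsunobu etherification under neutral conditions, in which only the free 4'-phenol is alkylated, the hydrogen-bonded 5-OH stays, and in the absence of base C2 cannot epimerize through the chalcone.

Step 6
Reactants: 8 (2S)-2-(4-benzyloxyphenyl)-5-hydroxy-7-methoxychroman-4-one
Product: 9 (2S)-2-(4-benzyloxyphenyl)-5-hydroxy-6-iodo-7-methoxychroman-4-one
Conditions: BnMe3N·ICl2 (1.05 equiv), CaCO3, CH2Cl2/MeOH, rt
Reagents that add atoms: benzyltrimethylammonium dichloroiodate, C[N+](C)(C)Cc1ccccc1.Cl[I-]Cl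
Why: Electrophilic aromatic iodination of the most electron-rich ring, where the free 5-OH directs dichloroiodate ortho to itself at C6 (the known preference of 5-hydroxy-7-alkoxy flavonoids, whereas 5-O-alkyl ethers react at C8) and CaCO3 takes up HCl without opening the pyranone ring.

Step 7
Reactants: 9 (2S)-2-(4-benzyloxyphenyl)-5-hydroxy-6-iodo-7-methoxychroman-4-one; 6 (S)-N-methoxy-3-[4-methoxy-3-(4,4,5,5-tetramethyl-1,3,2-dioxaborolan-2-yl)phenyl]-N-methyl-3-(triethylsilyloxy)propanamide
Product: 10 (S)-3-{3-[(2S)-2-(4-benzyloxyphenyl)-5-hydroxy-7-methoxy-4-oxochroman-6-yl]-4-methoxyphenyl}-N-methoxy-N-methyl-3-(triethylsilyloxy)propanamide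
Conditions: Pd(OAc)2 (5 mol %), SPhos (10 mol %), K3PO4, PhMe/H2O (10:1), 60 °C
Reagents that add atoms: none
Why: Suzuki–Miyaura coupling with a dialkylbiarylphosphine ligand that handles the doubly ortho-substituted iodide and the ortho-methoxy boronate, while the phenol reacts as its phenoxide, which makes the chromanone less prone to base-induced ring opening.

Step 8
Reactants: 11 2,2,6-trimethyl-4H-1,3-dioxin-4-one
Product: 12 2,2-dimethyl-6-(2-oxopropyl)-4H-1,3-dioxin-4-one
Conditions: 11 (2 equiv), LiN(SiMe3)2 (2 equiv), THF, −78 °C; AcCl (1 equiv); aq HCl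
Reagents that add atoms: acetyl chloride, CC(=O)Cl
Why: Vinylogous (γ) C-acylation of the lithium dienolate of the dioxinone with acetyl chloride, the second equivalent of dienolate taking up the more acidic product as its enolate.

Step 9
Reactants: 10 (S)-3-{3-[(2S)-2-(4-benzyloxyphenyl)-5-hydroxy-7-methoxy-4-oxochroman-6-yl]-4-methoxyphenyl}-N-methoxy-N-methyl-3-(triethylsilyloxy)propanamide; 12 2,2-dimethyl-6-(2-oxopropyl)-4H-1,3-dioxin-4-one
Product: 13 6-[(6S)-6-{3-[(2S)-2-(4-benzyloxyphenyl)-5-hydroxy-7-methoxy-4-oxochroman-6-yl]-4-methoxyphenyl}-2,4-dioxo-6-(triethylsilyloxy)hexyl]-2,2-dimethyl-4H-1,3-dioxin-4-one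
Conditions: 12 (3.5 equiv), LiN(iPr)2 (7 equiv), THF, −78 °C; then 10, −78 → −40 °C; AcOH, −78 °C
Reagents that add atoms: none
Why: Claisen condensation of a dicarbonyl-type dianion, in which the keto-dioxinone is deprotonated at the doubly activated CH2 and then at the terminal CH3, whose carbanion adds to the Weinreb amide to give a stable chelated adduct, while the lithium phenoxide formed first from the 5''-OH turns the unit-2 carbonyl into a vinylogous carboxylate that is neither attacked nor enolized, so C2'' is kept.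

Step 10
Reactants: 13 6-[(6S)-6-{3-[(2S)-2-(4-benzyloxyphenyl)-5-hydroxy-7-methoxy-4-oxochroman-6-yl]-4-methoxyphenyl}-2,4-dioxo-6-(triethylsilyloxy)hexyl]-2,2-dimethyl-4H-1,3-dioxin-4-one
Product: 15 (2S)-2-{3-[(2S)-2-(4-benzyloxyphenyl)-5-hydroxy-7-methoxy-4-oxochroman-6-yl]-4-methoxyphenyl}-6-[(2,2-dimethyl-4-oxo-4H-1,3-dioxin-6-yl)methyl]-2,3-dihydro-4H-pyran-4-one, via δ-hydroxy diketo-dioxinone 14 (not isolated)
Conditions: HF·pyridine, THF, 0 °C → rt; then TsOH·H2O (cat.), CH2Cl2, 0 °C
Reagents that add atoms: none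
Why: Fluoride removes the silyl ether and the δ-hydroxy β-diketone closes to the six-membered hemiketal, which acid dehydrates to the vinylogous ester (cyclodehydration to a 2,3-dihydro-4H-pyran-4-one); the C–O bond at the carbinol carbon is never broken, so the (S) centre becomes C2 unchanged, and the mild fluoride step avoids ionizing the p-methoxybenzylic position.

Step 11
Reactants: 15 (2S)-2-{3-[(2S)-2-(4-benzyloxyphenyl)-5-hydroxy-7-methoxy-4-oxochroman-6-yl]-4-methoxyphenyl}-6-[(2,2-dimethyl-4-oxo-4H-1,3-dioxin-6-yl)methyl]-2,3-dihydro-4H-pyran-4-one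
Product: 18 (2S)-2-{3-[(2S)-2-(4-benzyloxyphenyl)-5-hydroxy-7-methoxy-4-oxochroman-6-yl]-4-methoxyphenyl}-5,7-dihydroxychroman-4-one, via acylketene 16 (not isolated), via cyclohexadienone 17 (not isolated)
Conditions: dry PhMe, 110 °C, slow addition to 0.002 M, N2 sweep
Reagents that add atoms: none
Why: Proposed new method: retro-[4+2] loss of acetone from the dioxinone gives acylketene 16, whose ketone enolizes toward the exocyclic CH2 so that the pyranone C5=C6 enol-ether double bond, the new enol C=C and the ketene C=C form a dienylketene that closes by thermal 6π electrocyclization (equivalently, C-acylation of the nucleophilic enol-ether carbon C5 by the ketene) to cyclohexadienone 17, which tautomerizes to the phloroglucinol ring. The closest known chemistry is the thermolysis of diketo-dioxinones with aromatization to resorcylates and the dienylketene electrocyclization that ends the Danheiser benzannulation; capture of a dioxinone-derived acylketene by the α-carbon of a vinylogous ester has not been shown. Ring A closes through the C4a–C5 bond as a six-membered all-carbon 6π closure onto the ketene carbon. No lasting stereocenter is formed (C4a of 17 is lost on aromatization), and C2 and C2'' are untouched because no base or acid is present. The step needs C–C closure to win over O-closure and over intermolecular ketene capture: the only vinylogous-ester oxygen within reach is the ring ether O1, which cannot give a pyrone, and high dilution with slow addition, dry solvent, removal of acetone and the low nucleophilicity of the hydrogen-bonded 5''-OH suppress dimerization, phenol acylation and recombination.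

Step 12
Reactants: 18 (2S)-2-{3-[(2S)-2-(4-benzyloxyphenyl)-5-hydroxy-7-methoxy-4-oxochroman-6-yl]-4-methoxyphenyl}-5,7-dihydroxychroman-4-one
Product: 19 (2S)-2-{3-[(2S)-2-(4-benzyloxyphenyl)-5-hydroxy-7-methoxy-4-oxochroman-6-yl]-4-methoxyphenyl}-5-hydroxy-7-methoxychroman-4-one
Conditions: Me3SiCHN2 (1.2 equiv), PhMe/MeOH (4:1), 0 °C → rt
Reagents that add atoms: trimethylsilyldiazomethane, C[Si](C)(C)C=[N+]=[N-]
Why: Methylation of an acidic phenol with trimethylsilyldiazomethane in methanol, where only the 7-OH (para to the carbonyl, not hydrogen-bonded) reacts and the 5-OH and 5''-OH are held in hydrogen bonds to their carbonyls.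

Step 13
Reactants: 19 (2S)-2-{3-[(2S)-2-(4-benzyloxyphenyl)-5-hydroxy-7-methoxy-4-oxochroman-6-yl]-4-methoxyphenyl}-5-hydroxy-7-methoxychroman-4-one
Product: 20 (2S)-5-hydroxy-2-{3-[(2S)-5-hydroxy-2-(4-hydroxyphenyl)-7-methoxy-4-oxochroman-6-yl]-4-methoxyphenyl}-7-methoxychroman-4-one (CNP0150873.1)
Conditions: H2 (1 atm), 10% Pd/C, EtOAc/MeOH, rt
Reagents that add atoms: none
Why: Hydrogenolysis of the benzyl aryl ether over palladium on carbon, stopped after one equivalent of hydrogen so that the chromanone carbonyls and the benzylic C2–O bonds are not reduced.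

**Compound list**

1 | methyl 3-bromo-4-methoxybenzoate | COC(=O)c1ccc(OC)c(Br)c1 | starting material
2 | N-methoxy-N-methylacetamide | CC(=O)N(C)OC | starting material
3 | 3-(3-bromo-4-methoxyphenyl)-N-methoxy-N-methyl-3-oxopropanamide | CON(C)C(=O)CC(=O)c1ccc(OC)c(Br)c1 | intermediate
4 | (S)-3-(3-bromo-4-methoxyphenyl)-3-hydroxy-N-methoxy-N-methylpropanamide | CON(C)C(=O)C[C@H](O)c1ccc(OC)c(Br)c1 | intermediate
5 | (S)-3-(3-bromo-4-methoxyphenyl)-N-methoxy-N-methyl-3-(triethylsilyloxy)propanamide | CON(C)C(=O)C[C@H](O[Si](CC)(CC)CC)c1ccc(OC)c(Br)c1 | intermediate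
6 | (S)-N-methoxy-3-[4-methoxy-3-(4,4,5,5-tetramethyl-1,3,2-dioxaborolan-2-yl)phenyl]-N-methyl-3-(triethylsilyloxy)propanamide | CON(C)C(=O)C[C@H](O[Si](CC)(CC)CC)c1ccc(OC)c(B2OC(C)(C)C(C)(C)O2)c1 | intermediate
7 | (S)-sakuranetin, (2S)-5-hydroxy-2-(4-hydroxyphenyl)-7-methoxychroman-4-one | COc1cc(O)c2c(c1)O[C@H](c1ccc(O)cc1)CC2=O | starting material
8 | (2S)-2-(4-benzyloxyphenyl)-5-hydroxy-7-methoxychroman-4-one | COc1cc(O)c2c(c1)O[C@H](c1ccc(OCc3ccccc3)cc1)CC2=O | intermediate
9 | (2S)-2-(4-benzyloxyphenyl)-5-hydroxy-6-iodo-7-methoxychroman-4-one | COc1cc2c(c(O)c1I)C(=O)C[C@@H](c1ccc(OCc3ccccc3)cc1)O2 | intermediate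
10 | (S)-3-{3-[(2S)-2-(4-benzyloxyphenyl)-5-hydroxy-7-methoxy-4-oxochroman-6-yl]-4-methoxyphenyl}-N-methoxy-N-methyl-3-(triethylsilyloxy)propanamide | CON(C)C(=O)C[C@H](O[Si](CC)(CC)CC)c1ccc(OC)c(-c2c(OC)cc3c(c2O)C(=O)C[C@@H](c2ccc(OCc4ccccc4)cc2)O3)c1 | intermediate
11 | 2,2,6-trimethyl-4H-1,3-dioxin-4-one | CC1=CC(=O)OC(C)(C)O1 | starting material
12 | 2,2-dimethyl-6-(2-oxopropyl)-4H-1,3-dioxin-4-one | CC(=O)CC1=CC(=O)OC(C)(C)O1 | intermediate
13 | 6-[(6S)-6-{3-[(2S)-2-(4-benzyloxyphenyl)-5-hydroxy-7-methoxy-4-oxochroman-6-yl]-4-methoxyphenyl}-2,4-dioxo-6-(triethylsilyloxy)hexyl]-2,2-dimethyl-4H-1,3-dioxin-4-one | CC1(C)OC(=O)C=C(CC(=O)CC(=O)C[C@H](O[Si](CC)(CC)CC)c2ccc(OC)c(-c3c(OC)cc4c(c3O)C(=O)C[C@@H](c3ccc(OCc5ccccc5)cc3)O4)c2)O1 | intermediate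
14 | 6-[(6S)-6-{3-[(2S)-2-(4-benzyloxyphenyl)-5-hydroxy-7-methoxy-4-oxochroman-6-yl]-4-methoxyphenyl}-6-hydroxy-2,4-dioxohexyl]-2,2-dimethyl-4H-1,3-dioxin-4-one (δ-hydroxy diketo-dioxinone) | CC1(C)OC(=O)C=C(CC(=O)CC(=O)C[C@H](O)c2ccc(OC)c(-c3c(OC)cc4c(c3O)C(=O)C[C@@H](c3ccc(OCc5ccccc5)cc3)O4)c2)O1 | intermediate (not isolated)
15 | (2S)-2-{3-[(2S)-2-(4-benzyloxyphenyl)-5-hydroxy-7-methoxy-4-oxochroman-6-yl]-4-methoxyphenyl}-6-[(2,2-dimethyl-4-oxo-4H-1,3-dioxin-6-yl)methyl]-2,3-dihydro-4H-pyran-4-one | O=C1C[C@@H](c2ccc(OC)c(-c3c(OC)cc4c(c3O)C(=O)C[C@@H](c3ccc(OCc5ccccc5)cc3)O4)c2)OC(CC2=CC(=O)OC(C)(C)O2)=C1 | intermediate (key-step precursor)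
16 | (2S)-2-aryl-6-(2,4-dioxobut-3-en-1-yl)-2,3-dihydro-4H-pyran-4-one, aryl as in 15 (acylketene) | O=C=CC(=O)CC1=CC(=O)C[C@@H](c2ccc(OC)c(-c3c(OC)cc4c(c3O)C(=O)C[C@@H](c3ccc(OCc5ccccc5)cc3)O4)c2)O1 | intermediate (not isolated)
17 | (2S)-2-aryl-7-hydroxy-2,3-dihydro-4aH-chromene-4,5-dione, aryl as in 15 (cyclohexa-2,4-dienone tautomer of 18; C4a transient, configuration not defined) | O=C1C=C(O)C=C2O[C@H](c3ccc(OC)c(-c4c(OC)cc5c(c4O)C(=O)C[C@@H](c4ccc(OCc6ccccc6)cc4)O5)c3)CC(=O)C12 | intermediate (not isolated)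
18 | (2S)-2-{3-[(2S)-2-(4-benzyloxyphenyl)-5-hydroxy-7-methoxy-4-oxochroman-6-yl]-4-methoxyphenyl}-5,7-dihydroxychroman-4-one (7-O-desmethyl 4'''-O-benzyl target) | Oc1cc(O)c2c(c1)O[C@H](c1ccc(OC)c(-c3c(OC)cc4c(c3O)C(=O)C[C@@H](c3ccc(OCc5ccccc5)cc3)O4)c1)CC2=O | intermediate (key-step product)
19 | (2S)-2-{3-[(2S)-2-(4-benzyloxyphenyl)-5-hydroxy-7-methoxy-4-oxochroman-6-yl]-4-methoxyphenyl}-5-hydroxy-7-methoxychroman-4-one | COc1cc(O)c2c(c1)O[C@H](c1ccc(OC)c(-c3c(OC)cc4c(c3O)C(=O)C[C@@H](c3ccc(OCc5ccccc5)cc3)O4)c1)CC2=O | intermediate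
20 | (2S)-5-hydroxy-2-{3-[(2S)-5-hydroxy-2-(4-hydroxyphenyl)-7-methoxy-4-oxochroman-6-yl]-4-methoxyphenyl}-7-methoxychroman-4-one | COc1cc(O)c2c(c1)O[C@H](c1ccc(OC)c(-c3c(OC)cc4c(c3O)C(=O)C[C@@H](c3ccc(O)cc3)O4)c1)CC2=O | target

**Step count and risks**

Total step count: 13. Longest linear sequence: 10 steps (steps 1–4, 7, 9–13).

Steps most likely to fail:

Step 11 (Proposed new method). The acylketene may be consumed between molecules (dimerization, O-acylation of phenols of product already formed) or by traces of water (decarboxylation to a methyl ketone) faster than the enol-ether carbon closes onto it. The fallback uses known chemistry, sets out from 9 and returns at 19; ring A of unit 1 is then taken from a chromone and not built. Suzuki coupling of 9 with (5-chloro-2-methoxyphenyl)boronic acid (COc1ccc(Cl)cc1B(O)O; Pd(PPh3)4, K3PO4, dioxane/H2O, 80 °C, where C–I reacts and C–Cl does not) should give the chloro biaryl (2S)-2-(4-benzyloxyphenyl)-6-(5-chloro-2-methoxyphenyl)-5-hydroxy-7-methoxychroman-4-one F1. Borylation of the aryl chloride with B2(OH)4 (Pd(OAc)2/XPhos, KOAc, EtOH, 80 °C) should give the boronic acid {3-[(2S)-2-(4-benzyloxyphenyl)-5-hydroxy-7-methoxy-4-oxochroman-6-yl]-4-methoxyphenyl}boronic acid F2. Selective 7-O-methylation of purchasable 5,7-dihydroxychromone (Me3SiCHN2, MeOH) gives 5-hydroxy-7-methoxy-4H-chromen-4-one F3. Asymmetric conjugate addition of F2 to F3, catalysed by Pd(OCOCF3)2 and the t-BuPyOx antipode that delivers the (2S) series, should give 19 directly (any C2 epimer would be a separable diastereomer), and step 13 then follows.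

Step 9. Proton transfer to the dianion from the methylene next to the amide (followed by β-elimination of silanolate) or from unit 2, and base-induced aldol aromatization of the diketo-dioxinone on work-up, may outrun or undo acyl transfer. The fallback sets out from 5 and returns at 15, completing the chain before the fragments are joined. Claisen acylation of the dianion of 12 with the simple bromide 5 (no phenol, no second ketone) should give the diketo-dioxinone 6-[(6S)-6-(3-bromo-4-methoxyphenyl)-2,4-dioxo-6-(triethylsilyloxy)hexyl]-2,2-dimethyl-4H-1,3-dioxin-4-one F4. HF·pyridine and then catalytic TsOH should give the bromo dihydropyranone (2S)-2-(3-bromo-4-methoxyphenyl)-6-[(2,2-dimethyl-4-oxo-4H-1,3-dioxin-6-yl)methyl]-2,3-dihydro-4H-pyran-4-one F5. Miyaura borylation (B2pin2, PdCl2(dppf), KOAc, dioxane, 80 °C, below the temperature at which the dioxinone opens) should give the boronate (2S)-6-[(2,2-dimethyl-4-oxo-4H-1,3-dioxin-6-yl)methyl]-2-[4-methoxy-3-(4,4,5,5-tetramethyl-1,3,2-dioxaborolan-2-yl)phenyl]-2,3-dihydro-4H-pyran-4-one F6. Suzuki coupling of F6 with 9 (Pd(OAc)2/SPhos, K3PO4, 50 °C) should give 15.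

Step 7. Slow transmetalation at the doubly ortho-substituted iodide may let protodeboronation of 6 and phosphate-induced opening of the unit-2 pyranone ring (chalcone formation, loss of C2'' configuration) compete. The fallback sets out from 5 and returns at 10 by a base-free Stille union. Stannylation of 5 (Me3SnSnMe3, Pd(PPh3)4, PhMe, 100 °C) should give the arylstannane (S)-N-methoxy-3-[4-methoxy-3-(trimethylstannyl)phenyl]-N-methyl-3-(triethylsilyloxy)propanamide F7. Coupling of F7 with 9 under neutral, copper-assisted conditions (Pd2(dba)3, AsPh3, copper thiophene-2-carboxylate, NMP, rt → 40 °C) should give 10.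

Further compounds
F1 | step 11 | (2S)-2-(4-benzyloxyphenyl)-6-(5-chloro-2-methoxyphenyl)-5-hydroxy-7-methoxychroman-4-one | COc1ccc(Cl)cc1-c1c(OC)cc2c(c1O)C(=O)C[C@@H](c1ccc(OCc3ccccc3)cc1)O2
F2 | step 11 | {3-[(2S)-2-(4-benzyloxyphenyl)-5-hydroxy-7-methoxy-4-oxochroman-6-yl]-4-methoxyphenyl}boronic acid | COc1ccc(B(O)O)cc1-c1c(OC)cc2c(c1O)C(=O)C[C@@H](c1ccc(OCc3ccccc3)cc1)O2
F3 | step 11 | 5-hydroxy-7-methoxy-4H-chromen-4-one | COc1cc(O)c2c(=O)ccoc2c1
F4 | step 9 | 6-[(6S)-6-(3-bromo-4-methoxyphenyl)-2,4-dioxo-6-(triethylsilyloxy)hexyl]-2,2-dimethyl-4H-1,3-dioxin-4-one | CC1(C)OC(=O)C=C(CC(=O)CC(=O)C[C@H](O[Si](CC)(CC)CC)c2ccc(OC)c(Br)c2)O1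
F5 | step 9 | (2S)-2-(3-bromo-4-methoxyphenyl)-6-[(2,2-dimethyl-4-oxo-4H-1,3-dioxin-6-yl)methyl]-2,3-dihydro-4H-pyran-4-one | O=C1C[C@@H](c2ccc(OC)c(Br)c2)OC(CC2=CC(=O)OC(C)(C)O2)=C1
F6 | step 9 | (2S)-6-[(2,2-dimethyl-4-oxo-4H-1,3-dioxin-6-yl)methyl]-2-[4-methoxy-3-(4,4,5,5-tetramethyl-1,3,2-dioxaborolan-2-yl)phenyl]-2,3-dihydro-4H-pyran-4-one | O=C1C[C@@H](c2ccc(OC)c(B3OC(C)(C)C(C)(C)O3)c2)OC(CC2=CC(=O)OC(C)(C)O2)=C1
F7 | step 7 | (S)-N-methoxy-3-[4-methoxy-3-(trimethylstannyl)phenyl]-N-methyl-3-(triethylsilyloxy)propanamide | CON(C)C(=O)C[C@H](O[Si](CC)(CC)CC)c1ccc(OC)c([Sn](C)(C)C)c1
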